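**Assumptions (one line each)**
- Germacranolide numbering is used: C1 = ketal carbon, C4 = ether carbon bearing Me, C5=C6 = ylidene alkene, C8 = tiglate carbinol, C10 = CHMe, C13 = CH2OAc. The target is (1S,4R,8S,10R,5E) with a 2E tiglate.
- The Marshall propargylation is taken to give net inversion at the propargylic carbon (anti-SN2′ oxidative addition, then cyclic syn-SE2′ addition). If the sense is the opposite, the (R)-mesylate is used instead.

**Retrosynthetic overview**
1. The 10-membered ring is closed last, at the C5=C6 ylidene bond, by an intramolecular vinylogous aldol condensation of a butenolide γ-CH2 (C6) onto a C5 aldehyde held cis on a preformed 2-methoxyoxolane. The ring forces the 5E geometry.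
2. The seco-aldehyde comes from a C7–C8 Nozaki–Hiyama–Kishi coupling of a 4-iodobutenolide with a C8 aldehyde; C8 is then set by oxidation and CBS reduction and acylated with the tiglate.
3. The oxolane ketal carries C1–C5, C9 and C10. C4 comes from (R)-linalool, C10 from a Marshall propargylation, and C1 is fixed by ketalisation (anomer selection, later locked by the bicycle).
4. The iodobutenolide comes from but-2-yne-1,4-diol by propargylic carbonylation and iodolactonisation.
5. Ring order: butenolide (fragment), then oxolane ketal, then the 10-membered carbocycle; C13 PMB-to-acetate exchange finishes the synthesis.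

**Route**

Step 1
Reactants: 1, but-2-yne-1,4-diol (3 equiv)
Product: 2, 4-[(4-methoxybenzyl)oxy]but-2-yn-1-ol
Conditions: NaH (1 equiv), PMBCl, TBAI (cat.), THF/DMF, 0 °C to rt
Reagents that add atoms: 4-methoxybenzyl chloride, COc1ccc(CCl)cc1
Why: Williamson etherification of the mono-alkoxide of a symmetric diol used in excess gives the mono-PMB ether; no stereocentre is formed.

Step 2
Reactants: 2
Product: 3, methyl 4-[(4-methoxybenzyl)oxy]but-2-yn-1-yl carbonate
Conditions: ClCO2Me, pyridine, CH2Cl2, 0 °C
Reagents that add atoms: methyl chloroformate, COC(=O)Cl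
Why: O-acylation with a chloroformate installs the leaving group for propargylic palladium chemistry.

Step 3
Reactants: 3
Product: 4, methyl 2-{[(4-methoxybenzyl)oxy]methyl}buta-2,3-dienoate
Conditions: Pd2(dba)3·CHCl3 (2.5 mol %), PPh3 (10 mol %), CO (10 atm), MeOH, 45 °C
Reagents that add atoms: carbon monoxide, [C-]#[O+]; methanol, CO
Why: Tsuji carbonylation of a propargylic carbonate: SN2′ oxidative addition gives an allenyl-palladium species, and CO insertion with methanolysis (CO2 lost) gives the 2,3-dienoate.

Step 4
Reactants: 4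
Product: 5, 4-iodo-3-{[(4-methoxybenzyl)oxy]methyl}furan-2(5H)-one
Conditions: I2 (2 equiv), MeCN/H2O (15:1), rt
Reagents that add atoms: iodine, II
Why: Iodolactonisation of a 2,3-allenoate: iodonium formation on the distal C=C, 5-endo attack by the ester carbonyl oxygen and loss of the O-methyl group give the β-iodobutenolide with CH2OPMB at the α-carbon.

Step 5
Reactants: 6, (S)-but-3-yn-2-ol
Product: 7, (S)-but-3-yn-2-yl methanesulfonate
Conditions: MsCl, Et3N, CH2Cl2, −78 °C
Reagents that add atoms: methanesulfonyl chloride, CS(=O)(=O)Cl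
Why: O-sulfonylation does not break the C–O bond, so the stereocentre is retained.

Step 6
Reactants: 8, (R)-(−)-linalool
Product: 9, triethyl{[(3R)-3,7-dimethylocta-1,6-dien-3-yl]oxy}silane
Conditions: TESOTf, 2,6-lutidine, CH2Cl2, −78 to 0 °C
Reagents that add atoms: triethylsilyl triflate, CC[Si](CC)(CC)OS(=O)(=O)C(F)(F)F
Why: Silyl triflate silylation of the hindered tertiary allylic alcohol; the chiral-pool centre (future C4, R) is untouched.

Step 7
Reactants: 9
Product: 10, (4R)-4-methyl-4-[(triethylsilyl)oxy]hex-5-enal
Conditions: O3 (about 1 equiv, indicator end-point), pyridine (3 equiv), CH2Cl2, −78 °C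
Reagents that add atoms: ozone, [O-][O+]=O
Why: Chemoselective ozonolysis: the electron-rich trisubstituted alkene reacts much faster than the vinyl group next to the quaternary silyloxy carbon, and pyridine gives the aldehyde directly.

Step 8
Reactants: 10; 7 (1.5 equiv)
Product: 11, (3R,4S,7R)-3,7-dimethyl-7-[(triethylsilyl)oxy]non-8-en-1-yn-4-ol (anti; the minor C4 epimer converges in step 9)
Conditions: Pd(OAc)2 (5 mol %), PPh3 (5 mol %), Et2Zn (3 equiv), THF, −78 to −20 °C
Reagents that add atoms: none beyond reactant 7
Why: Marshall propargylation: the chiral allenylzinc from 7 adds through a cyclic SE2′ transition state, so the methyl-bearing centre (future C10, R) is set by the reagent while the carbinol configuration is irrelevant.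

Step 9
Reactants: 11
Product: 12, (3R,7R)-3,7-dimethyl-7-[(triethylsilyl)oxy]non-8-en-1-yn-4-one
Conditions: Dess–Martin periodinane, NaHCO3, CH2Cl2, 0 °C; used crude
Reagents that add atoms: none
Why: Dess–Martin oxidation under buffered, non-basic conditions converts both carbinol epimers to one ketone without enolising the propargylic α-centre (C10).

Step 10
Reactants: 12
Product: 13, (2S,5R)-2-[(2R)-but-3-yn-2-yl]-5-ethenyl-2-methoxy-5-methyloxolane
Conditions: PPTS (0.2 equiv), MeOH, HC(OMe)3, rt; separate the anomers and resubmit the (2R) anomer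
Reagents that add atoms: methanol, CO
Why: Acid removes the tertiary TES ether and the γ-hydroxy ketone ketalises through the cyclic oxocarbenium ion; C1 forms as an anomer mixture under thermodynamic control, the (2S) anomer (side chain cis to vinyl) is isolated and the other recycled.

Step 11
Reactants: 13
Product: 14, (3R)-3-[(2S,5R)-5-ethenyl-2-methoxy-5-methyloxolan-2-yl]butanal
Conditions: CpRu(MeCN)3PF6 (3 mol %), 5,5′-bis(trifluoromethyl)-2,2′-bipyridine (3 mol %), NMP/H2O (4:1), 25 °C
Reagents that add atoms: water, O
Why: Ruthenium-vinylidene anti-Markovnikov hydration converts only the terminal alkyne to the aldehyde (C8) under neutral conditions that leave the vinyl group and the ketal alone.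

Step 12
Reactants: 14; 5 (1.5 equiv)
Product: 15, 4-{(3R)-1-hydroxy-3-[(2S,5R)-5-ethenyl-2-methoxy-5-methyloxolan-2-yl]butyl}-3-{[(4-methoxybenzyl)oxy]methyl}furan-2(5H)-one (C8 epimers)
Conditions: CrCl2 (4 equiv), NiCl2 (2 mol %), DMSO, rt; used directly
Reagents that add atoms: none beyond reactant 5
Why: Nozaki–Hiyama–Kishi coupling: nickel inserts into the β-iodoenoate C–I bond and the alkenylchromium(III) adds only to the aldehyde without β-eliminating the allylic lactone oxygen; C8 stereochemistry is corrected in steps 13–14.

Step 13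
Reactants: 15
Product: 16, 4-{(3R)-3-[(2S,5R)-5-ethenyl-2-methoxy-5-methyloxolan-2-yl]butanoyl}-3-{[(4-methoxybenzyl)oxy]methyl}furan-2(5H)-one
Conditions: Dess–Martin periodinane, NaHCO3, CH2Cl2, 0 °C
Reagents that add atoms: none
Why: Dess–Martin oxidation merges both C8 epimers into one ketone and removes the free C8–OH that could translactonise.

Step 14
Reactants: 16
Product: 17, 4-{(1S,3R)-1-hydroxy-3-[(2S,5R)-5-ethenyl-2-methoxy-5-methyloxolan-2-yl]butyl}-3-{[(4-methoxybenzyl)oxy]methyl}furan-2(5H)-one
Conditions: (R)-Me-CBS (1 equiv), catecholborane (1.8 equiv), toluene, −78 °C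
Reagents that add atoms: none
Why: Corey–Bakshi–Shibata reduction: the α-branched alkenyl (butenolide) group acts as the large substituent and CH2R as the small one, so the (R)-catalyst delivers hydride to give the 8S alcohol, as for γ-keto enoates.

Step 15
Reactants: 17; 18, tigloyl chloride [(E)-2-methylbut-2-enoyl chloride]
Product: 19, (1S,3R)-3-[(2S,5R)-5-ethenyl-2-methoxy-5-methyloxolan-2-yl]-1-(4-{[(4-methoxybenzyl)oxy]methyl}-5-oxo-2,5-dihydrofuran-3-yl)butyl (2E)-2-methylbut-2-enoate
Conditions: pyridine, DMAP (5 mol %), CH2Cl2, 0 °C, immediately after step 14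
Reagents that add atoms: none beyond reactant 18
Why: Acylation of the secondary alcohol with the configurationally stable E acid chloride installs the tiglate and blocks C8–O from translactonisation or spiroketalisation.

Step 16
Reactants: 19
Product: 20, (1S,3R)-3-[(2S,5R)-5-formyl-2-methoxy-5-methyloxolan-2-yl]-1-(4-{[(4-methoxybenzyl)oxy]methyl}-5-oxo-2,5-dihydrofuran-3-yl)butyl (2E)-2-methylbut-2-enoate
Conditions: OsO4 (2 mol %), NaIO4 (4 equiv), 2,6-lutidine, dioxane/H2O (3:1), rt
Reagents that add atoms: osmium tetroxide, O=[Os](=O)(=O)=O, with sodium periodate, [Na+].[O-]I(=O)(=O)=O (source of the aldehyde oxygen)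
Why: Lemieux–Johnson cleavage: the isolated vinyl group is dihydroxylated much faster than the conjugated, electron-poor tiglate and butenolide alkenes, giving a non-enolisable C5 aldehyde.

Step 17 (key step)
Reactants: 20
Product: 21, 13-O-(4-methoxybenzyl)-13-deacetylvernolide-B (the bicyclic 10-membered ylidene butenolide; 1S,4R,8S,10R,5E)
Conditions: DBU (3 equiv), LiCl (10 equiv), MeCN, 1 mM (syringe pump), 0 to 25 °C; then Ac2O (6 equiv), DMAP (0.3 equiv), 25 to 45 °C
Reagents that add atoms: none (the transient acetate is eliminated)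
Why: Proposed new method: DBU reversibly deprotonates the butenolide γ-CH2 (C6) to the aromatic 2-furanolate, which adds through C6 to the non-enolisable C5 aldehyde held cis on the oxolane; acetylation of the aldolate and E1cB loss of acetate through the same furanolate make the condensation irreversible, and the ring allows only the C4/C7-cis (5E) alkene; the closest known chemistry is the one-pot silyloxyfuran aldol/DBU elimination route to γ-ylidenebutenolides, here run intramolecularly and without a silyl triflate so the ketal survives.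

Step 18
Reactants: 21
Product: 22, 13-O-deacetylvernolide-B
Conditions: DDQ (1.5 equiv), CH2Cl2/pH 7 buffer (10:1), 0 °C
Reagents that add atoms: none
Why: Oxidative PMB cleavage under buffered conditions spares the bridged methyl ketal, the esters and the electron-poor dienyl lactone.

Step 19
Reactants: 22
Product: 23, Vernolide-B
Conditions: Ac2O, pyridine, DMAP (cat.), CH2Cl2, 0 °C
Reagents that add atoms: acetic anhydride, CC(=O)OC(C)=O
Why: Acetylation of the primary allylic alcohol; with no γ-hydrogen left on the lactone, the 13-acetate can no longer be expelled by E1cB.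

**Compound list**

1 | but-2-yne-1,4-diol | OCC#CCO | starting material
2 | 4-[(4-methoxybenzyl)oxy]but-2-yn-1-ol | OCC#CCOCc1ccc(OC)cc1 | intermediate
3 | methyl 4-[(4-methoxybenzyl)oxy]but-2-yn-1-yl carbonate | COC(=O)OCC#CCOCc1ccc(OC)cc1 | intermediate
4 | methyl 2-{[(4-methoxybenzyl)oxy]methyl}buta-2,3-dienoate | C=C=C(COCc1ccc(OC)cc1)C(=O)OC | intermediate
5 | 4-iodo-3-{[(4-methoxybenzyl)oxy]methyl}furan-2(5H)-one | O=C1OCC(I)=C1COCc1ccc(OC)cc1 | intermediate
6 | (S)-but-3-yn-2-ol | C#C[C@H](C)O | starting material
7 | (S)-but-3-yn-2-yl methanesulfonate | C#C[C@H](C)OS(C)(=O)=O | intermediate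
8 | (R)-(−)-linalool | C=C[C@](C)(O)CCC=C(C)C | starting material
9 | (R)-linalool triethylsilyl ether | C=C[C@](C)(O[Si](CC)(CC)CC)CCC=C(C)C | intermediate
10 | (4R)-4-methyl-4-[(triethylsilyl)oxy]hex-5-enal | C=C[C@](C)(O[Si](CC)(CC)CC)CCC=O | intermediate
11 | (3R,4S,7R)-3,7-dimethyl-7-[(triethylsilyl)oxy]non-8-en-1-yn-4-ol | C#C[C@@H](C)[C@@H](O)CC[C@@](C)(O[Si](CC)(CC)CC)C=C | intermediate
12 | (3R,7R)-3,7-dimethyl-7-[(triethylsilyl)oxy]non-8-en-1-yn-4-one | C#C[C@@H](C)C(=O)CC[C@@](C)(O[Si](CC)(CC)CC)C=C | intermediate
13 | (2S,5R)-2-[(2R)-but-3-yn-2-yl]-5-ethenyl-2-methoxy-5-methyloxolane | C#C[C@@H](C)[C@]1(OC)CC[C@](C)(C=C)O1 | intermediate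
14 | (3R)-3-[(2S,5R)-5-ethenyl-2-methoxy-5-methyloxolan-2-yl]butanal | O=CC[C@@H](C)[C@]1(OC)CC[C@](C)(C=C)O1 | intermediate
15 | NHK adduct, C8 epimers (8-hydroxy seco compound) | OC(C[C@@H](C)[C@]1(OC)CC[C@](C)(C=C)O1)C2=C(COCc3ccc(OC)cc3)C(=O)OC2 | intermediate
16 | C8 ketone (4-acylbutenolide) | O=C(C[C@@H](C)[C@]1(OC)CC[C@](C)(C=C)O1)C2=C(COCc3ccc(OC)cc3)C(=O)OC2 | intermediate
17 | (8S)-alcohol | O[C@@H](C[C@@H](C)[C@]1(OC)CC[C@](C)(C=C)O1)C2=C(COCc3ccc(OC)cc3)C(=O)OC2 | intermediate
18 | tigloyl chloride | C/C=C(\C)C(Cl)=O | starting material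
19 | (8S)-tiglate, vinyl seco compound | C/C=C(\C)C(=O)O[C@@H](C[C@@H](C)[C@]1(OC)CC[C@](C)(C=C)O1)C2=C(COCc3ccc(OC)cc3)C(=O)OC2 | intermediate
20 | (8S)-tiglate, C5 aldehyde (cyclisation precursor) | C/C=C(\C)C(=O)O[C@@H](C[C@@H](C)[C@]1(OC)CC[C@](C)(C=O)O1)C2=C(COCc3ccc(OC)cc3)C(=O)OC2 | intermediate
21 | 13-O-(4-methoxybenzyl)-13-deacetylvernolide-B | C/C=C(\C)C(=O)O[C@H]1C[C@@H](C)[C@]2(OC)CC[C@](C)(/C=C3/OC(=O)C(COCc4ccc(OC)cc4)=C31)O2 | intermediate
22 | 13-O-deacetylvernolide-B | C/C=C(\C)C(=O)O[C@H]1C[C@@H](C)[C@]2(OC)CC[C@](C)(/C=C3/OC(=O)C(CO)=C31)O2 | intermediate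
23 | Vernolide-B | C/C=C(\C)C(=O)O[C@H]1C[C@@H](C)[C@]2(OC)CC[C@](C)(/C=C3/OC(=O)C(COC(C)=O)=C31)O2 | target

**Totals**
- Total steps: 19.
- Longest linear sequence: 14 steps (steps 6–19, from (R)-linalool). The butenolide branch (steps 1–4) and the mesylate (step 5) are convergent.

**Three steps most likely to fail, with fallbacks**

1. Step 17, ring-closing vinylogous aldol condensation. Risks are oligomerisation, attack through the α-carbon, E1cB loss of the C13 alkoxide from the furanolate, or no closure of the strained ring.
 Fallback: change the ring-closing bond. Join C5 to C6 first, intermolecularly, by a silyloxyfuran aldol of the iodobutenolide with the C5 aldehyde before the ketal is made (keeping C5–OSiR3 and C6–H). Then close the ring at C7–C8 by an intramolecular Nozaki–Hiyama–Kishi reaction, and form the ylidene last by E1cB elimination inside the ring.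

2. Steps 9–10, β,γ-alkynyl ketone and ketalisation. Risks are epimerisation or allene formation at C10, and an unfavourable anomer ratio at C1.
 Fallback: take C8 and C10 from the chiral pool. Trans-selective α-methylation of L-glutamic-acid-derived (S)-5-(trityloxymethyl)butyrolactone gives the (3R,5S) lactone, whose carbonyl is C1. Open it as the Weinreb amide and add the organolithium from the (R)-citramalic-acid-derived iodide (C2–C5). Ketalise, then build the butenolide on C7 by intramolecular Horner–Wadsworth–Emmons reaction of an α-acyloxy ketone.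

3. Step 14 (with step 15), CBS reduction of the 4-acylbutenolide. Risks are conjugate reduction, modest selectivity, and translactonisation of the free C8–OH to the 8,12-olide before acylation.
 Fallback: carry the lactone as a 3,4-disubstituted furan. Add the 3-furyllithium to aldehyde 14, oxidise, and reduce the aryl-type furyl ketone by asymmetric transfer hydrogenation. Acylate, then unveil the butenolide later by silyl-directed singlet-oxygen oxidation followed by borohydride reduction.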